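**Retrosynthetic overview**
1. Vitekwangin B 12 comes from its bis-silyl ether 11; the C3=C4 double bond of 11 comes from Saegusa dehydrogenation of tetralin-3-carbaldehyde 9; 9 comes from 8, which carries a bromine at C5 as a removable blocking group.
2. Key disconnection of 8: bonds C3–C2 and C1–C8a, made together in an enantioselective organo-SOMO radical–polar crossover annulation of 3-arylpropanal 4 (ring A, C4, C3, CHO) with cinnamyl silyl ether 7 (C2, C1, pendant ring).
3. Enabling feature: the formyl group on C3 gives the chiral enamine radical cation; the 3,4-dimethoxyphenyl ring on C1 stabilises the radical and cation at C1; C8a of ring A, ortho to the C8 methoxy group, closes ring B by Friedel–Crafts attack on C1.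
4. Ring A and the pendant ring are bought (1 and 5); ring B is the only ring formed, in step 6; the bromine at C5 blocks the competing site para to the methoxy group.
5. C3 is set by the catalyst and relays to C2 and C1; C3 later becomes sp2.

Key step: step 6

Remark: all bicyclic compounds carry the locants of the target (C1 aryl, C2 CH2O, C3 formyl-bearing carbon, C4, ring A = C4a, C5–C8, C8a).
Assumption: the (2S,5S) catalyst is taken to give C3 as R with all-trans addition; if the first run shows the mirror-image series at C1/C2, the (2R,5R) salt is used and nothing else changes.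

**Step 1**
Reactants: 1 methyl 3-(4-hydroxy-3-methoxyphenyl)propanoate
Product: 2 methyl 3-[4-(tert-butyldimethylsilyloxy)-3-methoxyphenyl]propanoate
Conditions: TBSCl (1.2 equiv), imidazole (2.5 equiv), DMF, rt
Reagents that add atoms: tert-butyldimethylsilyl chloride, CC(C)(C)[Si](C)(C)Cl
Why: Imidazole-promoted O-silylation of the phenol, with the methyl ester inert under these conditions.

**Step 2**
Reactants: 2 methyl 3-[4-(tert-butyldimethylsilyloxy)-3-methoxyphenyl]propanoate
Product: 3 methyl 3-[2-bromo-4-(tert-butyldimethylsilyloxy)-5-methoxyphenyl]propanoate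
Conditions: NBS (1.05 equiv), MeCN, 0 °C to rt
Reagents that add atoms: N-bromosuccinimide, O=C1CCC(=O)N1Br
Why: Electrophilic aromatic bromination, expected para to the methoxy group (the later C5) because the bulky, less donating silyloxy group disfavours its own ortho site and the site between chain and OMe is hindered.

**Step 3**
Reactants: 3 methyl 3-[2-bromo-4-(tert-butyldimethylsilyloxy)-5-methoxyphenyl]propanoate
Product: 4 3-[2-bromo-4-(tert-butyldimethylsilyloxy)-5-methoxyphenyl]propanal
Conditions: i-Bu2AlH (1.1 equiv), CH2Cl2, −78 °C; MeOH, then aq. KNaC4H4O6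
Reagents that add atoms: none
Why: Partial hydride reduction of the methyl ester by DIBAL-H, whose tetrahedral aluminium hemiacetal persists at −78 °C and releases the aldehyde on work-up, leaving the aryl bromide and aryl silyl ether untouched.

**Step 4**
Reactants: 5 methyl (E)-3-(3,4-dimethoxyphenyl)prop-2-enoate
Product: 6 (E)-3-(3,4-dimethoxyphenyl)prop-2-en-1-ol
Conditions: i-Bu2AlH (2.3 equiv), CH2Cl2, −78 to 0 °C; aq. KNaC4H4O6
Reagents that add atoms: none
Why: 1,2-Reduction of the enoate by DIBAL-H should give the allylic alcohol with the E geometry retained.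

**Step 5**
Reactants: 6 (E)-3-(3,4-dimethoxyphenyl)prop-2-en-1-ol
Product: 7 (E)-tert-butyl{[3-(3,4-dimethoxyphenyl)prop-2-en-1-yl]oxy}dimethylsilane
Conditions: TBSCl (1.2 equiv), imidazole (2.5 equiv), DMF, rt
Reagents that add atoms: tert-butyldimethylsilyl chloride, CC(C)(C)[Si](C)(C)Cl
Why: Silylation of the primary allylic alcohol gives a bulky, weakly nucleophilic ether oxygen that should not compete for the cation in step 6.

**Step 6**
Reactants: 4 3-[2-bromo-4-(tert-butyldimethylsilyloxy)-5-methoxyphenyl]propanal; 7 (E)-tert-butyl{[3-(3,4-dimethoxyphenyl)prop-2-en-1-yl]oxy}dimethylsilane (2.5 equiv)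
Product: 8 (1S,2R,3R)-5-bromo-7-(tert-butyldimethylsilyloxy)-2-[(tert-butyldimethylsilyloxy)methyl]-1-(3,4-dimethoxyphenyl)-8-methoxy-1,2,3,4-tetrahydronaphthalene-3-carbaldehyde (all-trans)
Conditions: (2S,5S)-5-benzyl-2-tert-butyl-3-methylimidazolidin-4-one·TFA (20 mol%), [Fe(phen)3](SbF6)3 (2.5 equiv), Na2HPO4 (2.5 equiv), H2O (2 equiv), DME, −30 °C
Reagents that add atoms: none
Why: The imidazolidinone condenses with aldehyde 4 to an enamine that the trivalent iron complex oxidises by one electron to a 3π-electron radical cation, electrophilic at C3; this adds to C2 of the electron-rich alkene 7, the 3,4-dimethoxybenzyl radical at C1 is oxidised by a second equivalent of oxidant to the cation (radical–polar crossover), and C8a of ring A captures it. The closest known reaction type is the enantioselective organo-SOMO formal (4+2) cycloaddition of 3-arylpropanals with styrenes, applied here to a 1,2-disubstituted styrene. Ring B, the only ring formed, closes by intramolecular Friedel–Crafts alkylation, a six-membered cation–arene closure (6-endo with respect to the C4a–C8a bond of ring A) through a chair-like transition state. C3 is set by the catalyst, whose benzyl group shields one face of the radical cation; C2 is set relative to C3 in the radical addition (staggered approach, alkene substituent anti to the benzylic arm); C1 is set relative to C2 in the ring closure, the aryl group going trans to the CH2OTBS group. The step needs regioselectivity on ring A, which the bromine at C5 secures by blocking the site para to the methoxy group so that only C8a can close a six-membered ring, and it needs a cation that lives long enough for this hindered closure, which the 3,4-dimethoxyphenyl group on C1 provides. Any C2 epimer is removed by chromatography at this stage, so the later loss of the C3 centre should not erode the enantiomeric purity at C1 and C2.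

**Step 7**
Reactants: 8 (1S,2R,3R)-5-bromo-7-(tert-butyldimethylsilyloxy)-2-[(tert-butyldimethylsilyloxy)methyl]-1-(3,4-dimethoxyphenyl)-8-methoxy-1,2,3,4-tetrahydronaphthalene-3-carbaldehyde
Product: 9 (1S,2R,3R)-7-(tert-butyldimethylsilyloxy)-2-[(tert-butyldimethylsilyloxy)methyl]-1-(3,4-dimethoxyphenyl)-8-methoxy-1,2,3,4-tetrahydronaphthalene-3-carbaldehyde
Conditions: H2 (1 atm), 10% Pd/C, Et3N (2 equiv), EtOAc, rt
Reagents that add atoms: none
Why: Palladium-catalysed hydrodehalogenation of the aryl bromide with Et3N as HBr scavenger; no alkene is present yet, and the aliphatic aldehyde, silyl ethers and C1/C2 centres should be unaffected (epimerisation at C3 would not matter).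

**Step 8**
Reactants: 9 (1S,2R,3R)-7-(tert-butyldimethylsilyloxy)-2-[(tert-butyldimethylsilyloxy)methyl]-1-(3,4-dimethoxyphenyl)-8-methoxy-1,2,3,4-tetrahydronaphthalene-3-carbaldehyde
Product: 10 (1S,2R)-7-(tert-butyldimethylsilyloxy)-2-[(tert-butyldimethylsilyloxy)methyl]-1-(3,4-dimethoxyphenyl)-8-methoxy-3-[(trimethylsilyloxy)methylidene]-1,2,3,4-tetrahydronaphthalene (E/Z mixture, used crude)
Conditions: Me3SiOTf (1.3 equiv), Et3N (2 equiv), CH2Cl2, 0 °C
Reagents that add atoms: trimethylsilyl trifluoromethanesulfonate, C[Si](C)(C)OS(=O)(=O)C(F)(F)F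
Why: Soft enolisation and O-silylation of the α-branched aldehyde, whose only α-hydrogen is on C3, should give the silyl enol ether without touching C1 or C2.

**Step 9**
Reactants: 10 (1S,2R)-7-(tert-butyldimethylsilyloxy)-2-[(tert-butyldimethylsilyloxy)methyl]-1-(3,4-dimethoxyphenyl)-8-methoxy-3-[(trimethylsilyloxy)methylidene]-1,2,3,4-tetrahydronaphthalene
Product: 11 (1S,2R)-7-(tert-butyldimethylsilyloxy)-2-[(tert-butyldimethylsilyloxy)methyl]-1-(3,4-dimethoxyphenyl)-8-methoxy-1,2-dihydronaphthalene-3-carbaldehyde
Conditions: Pd(OAc)2 (1.1 equiv), MeCN, rt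
Reagents that add atoms: none
Why: Saegusa–Ito oxidation, in which the palladium enolate at C3 should undergo β-hydride elimination of a benzylic C4 hydrogen to give the enal conjugated with ring A, whereas loss of the C2 hydrogen would give a more hindered, non-styrenic tetrasubstituted alkene.

**Step 10**
Reactants: 11 (1S,2R)-7-(tert-butyldimethylsilyloxy)-2-[(tert-butyldimethylsilyloxy)methyl]-1-(3,4-dimethoxyphenyl)-8-methoxy-1,2-dihydronaphthalene-3-carbaldehyde
Product: 12 vitekwangin B, (1S,2R)-1-(3,4-dimethoxyphenyl)-7-hydroxy-2-(hydroxymethyl)-8-methoxy-1,2-dihydronaphthalene-3-carbaldehyde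
Conditions: Bu4NF (2.5 equiv), AcOH (2.5 equiv), THF, 0 °C
Reagents that add atoms: none
Why: Fluoride-mediated cleavage of the aryl and the primary alkyl silyl ether, buffered with AcOH so that the phenol and the hydroxy enal are not exposed to strong base; C1 and C2 are not enolisable and should be retained.

**Compound list**
1 | methyl 3-(4-hydroxy-3-methoxyphenyl)propanoate | COC(=O)CCc1ccc(O)c(OC)c1 | starting material
2 | methyl 3-[4-(tert-butyldimethylsilyloxy)-3-methoxyphenyl]propanoate | COC(=O)CCc1ccc(O[Si](C)(C)C(C)(C)C)c(OC)c1 | intermediate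
3 | methyl 3-[2-bromo-4-(tert-butyldimethylsilyloxy)-5-methoxyphenyl]propanoate | COC(=O)CCc1cc(OC)c(O[Si](C)(C)C(C)(C)C)cc1Br | intermediate
4 | 3-[2-bromo-4-(tert-butyldimethylsilyloxy)-5-methoxyphenyl]propanal | O=CCCc1cc(OC)c(O[Si](C)(C)C(C)(C)C)cc1Br | intermediate
5 | methyl (E)-3-(3,4-dimethoxyphenyl)prop-2-enoate | COC(=O)/C=C/c1ccc(OC)c(OC)c1 | starting material
6 | (E)-3-(3,4-dimethoxyphenyl)prop-2-en-1-ol | OC/C=C/c1ccc(OC)c(OC)c1 | intermediate
7 | (E)-tert-butyl{[3-(3,4-dimethoxyphenyl)prop-2-en-1-yl]oxy}dimethylsilane | CC(C)(C)[Si](C)(C)OC/C=C/c1ccc(OC)c(OC)c1 | intermediate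
8 | (1S,2R,3R)-5-bromo-7-(tert-butyldimethylsilyloxy)-2-[(tert-butyldimethylsilyloxy)methyl]-1-(3,4-dimethoxyphenyl)-8-methoxy-1,2,3,4-tetrahydronaphthalene-3-carbaldehyde | COc1ccc([C@H]2c3c(c(Br)cc(O[Si](C)(C)C(C)(C)C)c3OC)C[C@@H](C=O)[C@@H]2CO[Si](C)(C)C(C)(C)C)cc1OC | intermediate
9 | (1S,2R,3R)-7-(tert-butyldimethylsilyloxy)-2-[(tert-butyldimethylsilyloxy)methyl]-1-(3,4-dimethoxyphenyl)-8-methoxy-1,2,3,4-tetrahydronaphthalene-3-carbaldehyde | COc1ccc([C@H]2c3c(ccc(O[Si](C)(C)C(C)(C)C)c3OC)C[C@@H](C=O)[C@@H]2CO[Si](C)(C)C(C)(C)C)cc1OC | intermediate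
10 | (1S,2R)-7-(tert-butyldimethylsilyloxy)-2-[(tert-butyldimethylsilyloxy)methyl]-1-(3,4-dimethoxyphenyl)-8-methoxy-3-[(trimethylsilyloxy)methylidene]-1,2,3,4-tetrahydronaphthalene (E/Z mixture) | COc1ccc([C@H]2c3c(ccc(O[Si](C)(C)C(C)(C)C)c3OC)CC(=CO[Si](C)(C)C)[C@@H]2CO[Si](C)(C)C(C)(C)C)cc1OC | intermediate
11 | (1S,2R)-7-(tert-butyldimethylsilyloxy)-2-[(tert-butyldimethylsilyloxy)methyl]-1-(3,4-dimethoxyphenyl)-8-methoxy-1,2-dihydronaphthalene-3-carbaldehyde | COc1ccc([C@H]2c3c(ccc(O[Si](C)(C)C(C)(C)C)c3OC)C=C(C=O)[C@@H]2CO[Si](C)(C)C(C)(C)C)cc1OC | intermediate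
12 | vitekwangin B, (1S,2R)-1-(3,4-dimethoxyphenyl)-7-hydroxy-2-(hydroxymethyl)-8-methoxy-1,2-dihydronaphthalene-3-carbaldehyde | COc1ccc([C@H]2c3c(ccc(O)c3OC)C=C(C=O)[C@@H]2CO)cc1OC | target

**Step count and risks**
Total steps: 10. Longest linear sequence: 8 (steps 1, 2, 3, 6, 7, 8, 9, 10).

Steps most likely to fail:

1. Step 6. The benzylic cation at C1 may be lost to proton loss from C2 or to capture by water before the flanked position C8a closes ring B, and the alkene face may be poorly differentiated in the radical addition, which costs yield when the C2 epimer is removed. The fallback sets out from 4 and 7 and comes back at 8. The union is run as the known carbo-oxidation variant with the same imidazolidinone salt, (NH4)2Ce(NO3)6 as oxidant and NaHCO3 in DME at −40 °C; nitrate delivered by tetravalent cerium traps C1 and should give the γ-nitrooxy aldehyde (2R,3R)-2-{[2-bromo-4-(tert-butyldimethylsilyloxy)-5-methoxyphenyl]methyl}-3-[(tert-butyldimethylsilyloxy)methyl]-4-(3,4-dimethoxyphenyl)-4-(nitrooxy)butanal F1 as a mixture of epimers at the nitrate carbon. In a separate operation the benzylic nitrate is ionised with BF3·OEt2 in CH2Cl2 (−40 to 0 °C), a Lewis-acid Friedel–Crafts alkylation whose time and temperature can be tuned for the hindered closure at C8a independently of the oxidation; this should give 8 with the aryl group trans to the C2 substituent.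

2. Step 9. β-Hydride elimination may take the C2 hydrogen instead of a C4 hydrogen, which moves the double bond to C2=C3 and erases the C2 centre, or the palladium enolate may simply be protonated back to 9. The fallback sets out from 10 and comes back at 11. N-Bromosuccinimide in THF at −78 °C should convert 10 into the α-bromo aldehyde (1S,2S)-3-bromo-7-(tert-butyldimethylsilyloxy)-2-[(tert-butyldimethylsilyloxy)methyl]-1-(3,4-dimethoxyphenyl)-8-methoxy-1,2,3,4-tetrahydronaphthalene-3-carbaldehyde F2 (both epimers at C3). Li2CO3 and LiBr in DMF at 100 °C then remove HBr in a polar anti elimination that uses one of the two benzylic C4 hydrogens, giving 11.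

3. Step 2. Bromination may go partly ortho to the silyloxy group, and HBr traces may cleave the aryl silyl ether. The fallback sets out from 1 and comes back at 3. Ac2O in pyridine gives the aryl acetate methyl 3-(4-acetoxy-3-methoxyphenyl)propanoate F3, in which the acylated oxygen no longer activates its ortho position. Br2 with NaOAc in AcOH should then brominate only para to the methoxy group, giving methyl 3-(4-acetoxy-2-bromo-5-methoxyphenyl)propanoate F4. K2CO3 in MeOH removes the acetate to give the phenol methyl 3-(2-bromo-4-hydroxy-5-methoxyphenyl)propanoate F5, and TBSCl with imidazole in DMF gives 3.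

**Further compounds**
F1 | step 6 | (2R,3R)-2-{[2-bromo-4-(tert-butyldimethylsilyloxy)-5-methoxyphenyl]methyl}-3-[(tert-butyldimethylsilyloxy)methyl]-4-(3,4-dimethoxyphenyl)-4-(nitrooxy)butanal (epimers at C4) | Brc1cc(O[Si](C)(C)C(C)(C)C)c(OC)cc1C[C@@H](C=O)[C@@H](C(O[N+](=O)[O-])c1ccc(OC)c(OC)c1)CO[Si](C)(C)C(C)(C)C
F2 | step 9 | (1S,2S)-3-bromo-7-(tert-butyldimethylsilyloxy)-2-[(tert-butyldimethylsilyloxy)methyl]-1-(3,4-dimethoxyphenyl)-8-methoxy-1,2,3,4-tetrahydronaphthalene-3-carbaldehyde (epimers at C3) | COc1ccc([C@H]2c3c(ccc(O[Si](C)(C)C(C)(C)C)c3OC)CC(Br)(C=O)[C@@H]2CO[Si](C)(C)C(C)(C)C)cc1OC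
F3 | step 2 | methyl 3-(4-acetoxy-3-methoxyphenyl)propanoate | COC(=O)CCc1ccc(OC(C)=O)c(OC)c1
F4 | step 2 | methyl 3-(4-acetoxy-2-bromo-5-methoxyphenyl)propanoate | COC(=O)CCc1cc(OC)c(OC(C)=O)cc1Br
F5 | step 2 | methyl 3-(2-bromo-4-hydroxy-5-methoxyphenyl)propanoate | COC(=O)CCc1cc(OC)c(O)cc1Br
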